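You read the south run at 54 min and again at 67 min, and target moves from 0.110 M to 0.112 M, a step smaller than the scatter of 0.003 M. So the readings of the south run have flattened, though its target stands far below the charge of 0.300 M.

| flask | starting material | catalyst | time |
|---|---|---|---|
| south | 0.300 M | 0.0300 M |  |
| west | 0.300 M | 0.0150 M |  |
| south-east | 0.450 M | 0.0300 M |  |
| south-west | 0.620 M | 0.0300 M | 67 min |

| run | time / min | [target] / M |
|---|---|---|
| south run | 13 | 0.064 |
| south run | 27 | 0.085 |
| south run | 40 | 0.100 |
| south run | 54 | 0.110 |
| south run | 67 | 0.112 |
| west run | 13 | 0.035 |
| west run | 27 | 0.055 |
| west run | 40 | 0.065 |
| west run | 54 | 0.076 |
| west run | 67 | 0.080 |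
| south-east run | 13 | 0.076 |
| south-east run | 27 | 0.106 |
| south-east run | 40 | 0.122 |
| south-east run | 54 | 0.137 |
| south-east run | 67 | 0.135 |

(scatter of a reading: 0.003 M)

- Overall: starting material -> target, with catalyst as catalyst.
- Constant volume, constant temperature.
- Readings of a species count what is bound in complexes too.
- An order is taken over about fifteen percent of the charge, up and down.

- apparent order in [catalyst] of the starting rate, round the charge of the south run (the rate where two percent of its starting material have turned into target)
- apparent order in [starting material] of the starting rate, round the charge of the south run (the rate where two percent of its starting material have turned into target) (one fixed amount of target, the same in the runs compared)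
- target in the south-west run at 67 min, as a share of the starting material charged

The first readings give you rough orders of 0.871 in [catalyst] and 0.424 in [starting material], but these are averages over 13 min, not starting rates.

Now take the mean of the last two readings of each run. In the south run that mean is 37.0% of its charge and in the south-east run 30.2%, a smaller share. My own reckoning takes this as a second-order loss of starting material. In such a loss each halving of [starting material] takes twice as long as the one before, while target forms half as fast, if its rate follows [starting material]. So each halving yields the same amount of target, the target per halving, and each doubling of the charge, read at the same late time, adds one such step.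

The south-east charge lies 0.585 doublings above the south charge, and the south-east mean in molar terms lies higher than the south one, so the readings give 0.0427 M per halving. The south-west charge lies 0.462 doublings above the south-east one, so I expect 0.156 M, which is 25.1% of its charge.

The forecast says 1.2, 0.35 and 26%, and its picture differs from mine: “It points to catalyst dying or being sequestered, probably by product.”

The simulation gives 0.83, 0.91 and 25.9%, from these steps:

    catalyst + starting material ⇌ catalyst-substrate complex, settled at all times (0.5690 L mol⁻¹)
    catalyst-substrate complex → target + catalyst (1.356 min⁻¹)
    2 starting material → homo dimer (0.1632 L mol⁻¹ min⁻¹)
    starting material → target (0.005484 min⁻¹)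

A power-law fit gives 37.5% for the south-west run. The 25.9% of that run is 0.160 M, or 3.75 halvings at 0.0427 M. In the south-east run, a quarter of the charge comes to 2.63 halvings. The first half-life of the homo dimer step there is 6.81 min, and that many halvings take 35.4 min by that step alone. The south-east run reached a quarter at 29.8 min.

All runs are calculated with constants of no real substance; scatter was added.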